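## Structural features

The target 20 is a furofuran lignan. Two tetrahydrofuran rings share the C1–C5 bond in a cis-fused 3,7-dioxabicyclo[3.3.0]octane (ring 1 = C1, C2, O3, C4, C5; ring 2 = C1, C5, C6, O7, C8). C1 is a fully substituted ring-fusion carbinol and C5 the ring-fusion CH. Ring A (4-hydroxy-3-methoxyphenyl) sits on C2 next to the carbinol, and ring B (3,4-dimethoxyphenyl) on C6 next to C5. The four stereocentres C2, C1, C5 and C6 are contiguous, (1S,2R,5R,6S), and both aryl groups lie on the convex face, each cis to the OH or H of the neighbouring fusion carbon. The fragile groups are the two electron-rich benzylic ether bonds C2–O3 and C6–O7 (ionised by acid, cleaved by hydrogenolysis), the free phenol para to C2 (ring 1 can open through a quinone methide) and the tertiary alcohol. The real difficulty is the oxygen-bearing quaternary C1 flanked by stereocentres on both sides, in a skeleton whose halves differ only by the C1 hydroxyl and one O-methyl group, to be made as one enantiomer from achiral materials. The key step uses the fact that C6 is at the aldehyde oxidation level (it carries O7, ring B and one bond to C5), that C5 becomes nucleophilic once C4 is a lactone carbonyl, and that O7 is tied to C1 through C8: an arylidene acetal across the C1 and C8 oxygens therefore holds C6 within reach of C5, and ring 2 closes by one C–C bond.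

## Logic of the disconnections

20 to 19: only the phenolic O–Si bond is cut. The phenol stays masked to the end so that no quinone methide can form from the C2–O3 bond. The forward step must be neither acidic nor reductive, because both benzylic ethers are already in place.

19 to 17 (through 18): the O3–C4 bond is cut. C4 is a primary carbon, so ring 1 can be closed by the C2 oxygen displacing a leaving group on C4 without touching C2. This opens ring 1 to a triol. It demands that the primary hydroxyl be activated selectively beside a benzylic and a tertiary one.

17 to 16: C4 is raised to the carboxyl level and ring 1 becomes a lactone. No bond of the skeleton changes, but C5 becomes an α-carbon and hence a latent nucleophile. The forward reduction must spare the aryl silyl ether.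

16 to 12 (through 13, 14 and 15): the C5–C6 bond is cut and C6 is returned to an acetal carbon bridging the C1 and C8 oxygens. This removes ring 2 and the stereocentres C5 and C6 at once and leaves only C1 and C2 to be made. The forward step needs ionisation of the acetal on the C1 side, bonding of C5 on the face of C8, and ring B on the convex face.

12 to 9 and 10 (through 11): the two C6–O bonds are cut. This separates ring B as a commercial aldehyde from a lactone diol that carries all the remaining stereochemistry. The forward acetalisation must be mild enough to leave the benzylic lactone C2–O3 bond alone.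

9 to 7 (through 8): the C2–O3 bond is cut and the carboxyl is reconnected to the C8 oxygen, so that the C1 and C2 oxygens become one epoxide. Two stereocentres become a single cis-delivered oxygen. The forward step needs rearside attack of the carboxyl on C2 only, so that C2 is inverted and C1 is retained.

7 to 6: the epoxide oxygen is removed. Both stereocentres now stem from one catalytic, face-selective oxygen transfer to an (E)-olefin, which demands reliable facial selectivity and a single olefin geometry.

6 to 5 to 3 (through 4): the silyl group is removed and C8 is returned to the ester level. The C8–O bond of the lactone comes from reduction of a conjugated ester while the other carboxyl is a free acid. The reduction must distinguish ester from carboxylate.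

3 to 1 and 2: the C1=C2 double bond is cut. 2 supplies C1, C4, C5 and C8, and 1 supplies C2 with ring A. The forward condensation must give the (E)-olefin and two differentiated carboxyl groups in one operation.

## Other disconnections considered

Alternative 1: The cut is through C1–C2 and C2–O3, so that C2 with ring A returns to aldehyde A3 (the silyl ether of 1) and the rest is lactone A2, in which ring 2 is a γ-lactone with C8 as carbonyl, C1 silyloxylated and C5 carrying a silyloxymethyl group. In the forward step A2 is taken to its tetrasubstituted α-silyloxy ketene acetal, Me3SiOTf condenses A3 with the C4 silyl ether to the O3=C2 oxocarbenium ion, and C1 attacks it to close ring 1 and give A1.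
- In its favour: ring A arrives late, which is more convergent and better for analogues than the chosen plan. Two skeletal bonds (C–C and C–O) and the quaternary carbinol form in one step. The nucleophilic carbon has no leaving group in the β-position, which is a real advantage over the chosen plan, where the C1 oxygen is β to C5.
- Against it: an α-silyloxy lactone is not enolised by soft silylation, so a strong amide base and a separate step would be needed. The C–C bond is made at a fully substituted carbon onto a well-stabilised, sluggish oxocarbenium ion that has to be assembled intermolecularly. C2 would be set by exo/endo preference in the closure rather than stereospecifically.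
- Comparison: the mechanism is of the same family (equal). The endgame of lactone reduction, ether closure and desilylation is equal in length. A2 needs its own enantioselective synthesis of two stereocentres, so the overall count is expected to be no shorter. The chosen plan is safer at the quaternary centre because C1 is made early by oxygen transfer and never by C–C bond formation.

Alternative 2: The cut is through C1–C2 and C4–C5, with O3 inserted afterwards. In the forward step acid chloride A6 and an amine give aryl ketene A7, which adds to silyl enol ether A5 in a [2+2] cycloaddition (carbonyl carbon to C5, aryl-bearing carbon to C1) to give cyclobutanone A4. Baeyer–Villiger migration of the benzylic C2 would then give lactone A8, the bis-silyl analogue of 16.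
- In its favour: two C–C bonds and the oxygenated quaternary C1 form in one step, which is more than the chosen key step forms. The polarity of ketene and enol ether fixes the regiochemistry. Ring B on C6 should steer the ketene to the opposite face, so C5 and C1 follow from C6; this is equal to the chosen plan in control of the ring fusion.
- Against it: monoaryl ketenes dimerise readily. The larger ketene substituent normally ends on the concave face of the bicycle, which would place ring A endo, opposite to what 20 needs, so an epimerisation α to the cyclobutanone would have to be added. A5 requires regioselective enolisation away from the oxygen-bearing C8 and can aromatise or lose its C6 configuration. A peracid has to be used beside two electron-rich arenes.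
- Comparison: A8 is reached one oxidation step later than 16 is reached in the chosen plan, and A5 needs its own asymmetric synthesis, so step economy is worse. The chosen plan fixes C2 by a stereospecific displacement, where this alternative relies on a correction.

Alternative 3: The cut is through C1–C2 only, leaving furanone A10 with ring A attached as a benzyl ether through O3 and C4. In the forward step irradiation excites the C1 ketone, which abstracts a benzylic hydrogen from C2 (the δ-position; O3 occupies the γ-position). The 1,5-biradical closes the C1–C2 bond and gives A9 with the carbinol formed in the same event; fluoride would then give 20.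
- In its favour: the complete skeleton appears at the final oxidation level. One step follows the key step against three in the chosen plan, so this alternative is clearly better in step economy after the key step and in redox economy. The cis fusion is enforced by the short tether (equal).
- Against it: an excited ketone beside two electron-rich arenes invites charge-transfer quenching. α-Cleavage (Norrish type 1) of the α-alkoxy ketone and reverse hydrogen transfer compete. C2 is set by radical recombination, so a mixture of exo and endo aryl is to be expected. Throughput of a photoreaction is limited, and A10 still needs an enantioselective synthesis.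
- Comparison: the chosen plan is longer after the key step but sets every stereocentre by closed-shell, stereospecific or tether-controlled events. This alternative trades that predictability for brevity.

Key step: step 7

Assumptions and design remarks:
- Assumption: the sense of induction in step 4 is taken from the spiro transition-state model for (E)-trisubstituted styrene-type olefins. By that model the D-fructose-derived ketone gives the (2R,3R)-epoxide, so the L-fructose-derived ketone (purchasable, or made from L-sorbose) is used for the required (2S,3S)-epoxide.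
- Remark: the phenol is carried as its triisopropylsilyl ether and not as a tert-butyldimethylsilyl ether. It is stable to carbonate buffer, hydroxide and LiAlH4 and is still cleaved by fluoride. It is introduced after the Stobbe condensation, because no aryl silyl ether would survive the alkoxide.
- Remark: the ring closure of step 7 is a 5-(enolexo)-endo-trig process. Its first product is the C1 trimethylsilyl ether 15, so an acidic work-up is part of the step.
- Remark: 12 is used as the mixture of its two acetal epimers.

## Route

Step 1
Reactants: 1 vanillin; 2 dimethyl succinate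
Product: 3 (E)-4-(4-hydroxy-3-methoxyphenyl)-3-(methoxycarbonyl)but-3-enoic acid
Conditions: LiOMe (3.5 equiv), MeOH, reflux; then 2 M HCl, 0 °C
Reagents that add atoms: none
Why: Stobbe condensation: the succinate enolate adds to the aldehyde, the aldolate closes to a paraconic ester and E1cB ring opening gives the half-ester with the aryl trans to the conjugated ester (E) and with the two carboxyl groups differentiated; the lithium phenoxide is what should let the unprotected hydroxy aldehyde react.

Step 2
Reactants: 3
Product: 5 (E)-4-(4-hydroxy-3-methoxybenzylidene)dihydrofuran-2(3H)-one, via hydroxy acid 4 (not isolated)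
Conditions: i-Bu2AlH (5 equiv), THF, −78 → 0 °C; aq. KNaC4H4O6; then 1 M HCl to pH 3, rt
Reagents that add atoms: none
Why: 1,2-Reduction of the conjugated methyl ester by i-Bu2AlH while phenol and acid are held as unreactive aluminium phenoxide and carboxylate; on acidification hydroxy acid 4 should close to the γ-lactone (acid-catalysed lactonisation) with the olefin geometry unchanged.

Step 3
Reactants: 5
Product: 6 (E)-4-[3-methoxy-4-(triisopropylsilyloxy)benzylidene]dihydrofuran-2(3H)-one
Conditions: i-Pr3SiCl (1.2 equiv), imidazole (2.5 equiv), DMF, rt
Reagents that add atoms: triisopropylsilyl chloride, CC(C)[Si](Cl)(C(C)C)C(C)C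
Why: Imidazole-mediated silylation of the only hydroxyl; the bulky aryl silyl ether is chosen to survive the carbonate buffer of step 4, the hydroxide of step 5 and the hydride of step 8.

Step 4
Reactants: 6
Product: 7 (2S,3S)-2-[3-methoxy-4-(triisopropylsilyloxy)phenyl]-1,5-dioxaspiro[2.4]heptan-6-one
Conditions: L-fructose-derived Shi ketone (0.3 equiv), KHSO5 (as 2KHSO5·KHSO4·K2SO4, 1.5 equiv), K2CO3 (6 equiv), Bu4NHSO4 (cat.), MeCN–CH2(OMe)2/aq. Na2B4O7 buffer (pH 10.5), −5 → 0 °C; crude product used directly
Reagents that add atoms: potassium peroxymonosulfate, [K+].[O-]S(=O)(=O)OO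
Why: Shi asymmetric epoxidation: the chiral dioxirane transfers oxygen suprafacially through a spiro transition state to the electron-rich (E)-trisubstituted olefin, so C1 and C2 are set together and the L-configured ketone should give the (2S,3S)-epoxide; the basic buffer protects the acid-labile aryl epoxide.

Step 5
Reactants: 7
Product: 9 (4S,5R)-4-hydroxy-4-(hydroxymethyl)-5-[3-methoxy-4-(triisopropylsilyloxy)phenyl]dihydrofuran-2(3H)-one, via epoxy carboxylate 8 (not isolated)
Conditions: LiOH (1.1 equiv), THF–H2O, 0 °C; then AcOH (1.1 equiv), 0 °C → rt
Reagents that add atoms: lithium hydroxide, [Li+].[OH-]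
Why: Saponification gives carboxylate 8, which after mild acidification should open the epoxide at the benzylic carbon from the rear (epoxy-acid lactonisation in the 5-endo mode, the only alternative being a β-lactone), so C2 is inverted to (R) while the C1–O bond and its configuration are kept; the lactone thereby moves from the C8 oxygen to C2 and the C1/C8 diol is set free.

Step 6
Reactants: 9; 10 veratraldehyde
Product: 12 (5S,6R)-2-(3,4-dimethoxyphenyl)-6-[3-methoxy-4-(triisopropylsilyloxy)phenyl]-1,3,7-trioxaspiro[4.4]nonan-8-one as both acetal epimers, via dimethyl acetal 11 (not isolated)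
Conditions: HC(OMe)3 (2 equiv), PPTS (0.1 equiv), CH2Cl2, rt → 40 °C
Reagents that add atoms: none
Why: Acid-catalysed transacetalisation: 10 is converted in the flask into dimethyl acetal 11, which exchanges with the tertiary/primary 1,2-diol to the five-membered arylidene acetal; the acetal centre forms unselectively, which is of no consequence because it becomes planar in step 7.

Step 7
Reactants: 12
Product: 16 (1S,2R,5R,6S)-6-(3,4-dimethoxyphenyl)-1-hydroxy-2-[3-methoxy-4-(triisopropylsilyloxy)phenyl]-3,7-dioxabicyclo[3.3.0]octan-4-one, via silyl ketene acetal 13 (not isolated), via oxocarbenium triflate 14 (not isolated), via trimethylsilyl ether 15 (not isolated)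
Conditions: Et3N (2.2 equiv), Me3SiOTf (3.0 equiv), CH2Cl2, −78 → −20 °C; then 1 M HCl, THF, 0 °C
Reagents that add atoms: none
Why: Et3N/Me3SiOTf should first turn the lactone into silyl ketene acetal 13 by soft enolisation (C5 is the only α-carbon); the excess Me3SiOTf should then silylate the acetal oxygen on C1 and cleave its bond to C6, giving the aryl-stabilised (E)-oxocarbenium ion 14 held to C1 through C8 and O7. C5 adds to C6 in an intramolecular Mukaiyama aldol-type addition to an acetal, the carbon analogue of a Petasis–Ferrier rearrangement; loss of the silyl group from the lactone oxygen restores the carbonyl as silyl ether 15, which the acidic work-up cleaves to 16. Ring 2 closes in the 5-(enolexo)-endo-trig mode, with the nucleophilic C4=C5 bond outside the new ring and the O7=C6 bond inside it, which is an accessible mode for oxocarbenium ions. C5 is controlled by C1: the tether through C8 can reach only the face of the ketene acetal that carries C8, so the fusion must be cis and H5 ends cis to the C1 oxygen. C6 is controlled by the (E) geometry of the ion and by ring 1: the transition state that turns ring B outward to the convex face, trans to C4, should be preferred over the one that pushes it under the silyloxy-bearing C4. The selectivity needed is the site of ionisation; cleavage on the primary side gives an ion that could close only a four-membered ring, should return to the acetal and so drain through 14. β-Elimination of the C1 oxygen is held back because that oxygen is an acetal oxygen in 13 and a silyl ether in 14 and no metal enolate is present; C1 and C2 are not touched.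

Step 8
Reactants: 16
Product: 17 (3S,4R,5S)-5-(3,4-dimethoxyphenyl)-3-{(R)-hydroxy[3-methoxy-4-(triisopropylsilyloxy)phenyl]methyl}-4-(hydroxymethyl)oxolan-3-ol
Conditions: LiAlH4 (2.5 equiv), THF, 0 °C; then H2O, aq. NaOH
Reagents that add atoms: none
Why: LiAlH4 reduction of the lactone to the 1,4-diol; no C–O bond at a stereocentre is broken, and the aryl silyl ether and the benzylic ether of ring 2 should be inert at 0 °C.

Step 9
Reactants: 17
Product: 19 (1S,2R,5R,6S)-6-(3,4-dimethoxyphenyl)-2-[3-methoxy-4-(triisopropylsilyloxy)phenyl]-3,7-dioxabicyclo[3.3.0]octan-1-ol, via primary mesylate 18 (not isolated)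
Conditions: MsCl (1.1 equiv), pyridine, CH2Cl2, −10 °C → rt
Reagents that add atoms: none
Why: Selective sulfonylation of the primary hydroxyl (the benzylic and tertiary hydroxyls react far more slowly in pyridine) and intramolecular Williamson etherification by the C2 hydroxyl in the 5-exo-tet mode; the displacement takes place at C4, so C2 keeps its configuration, and closure through the tertiary hydroxyl would need a four-membered ring.

Step 10
Reactants: 19
Product: 20 (1S,2R,5R,6S)-6-(3,4-dimethoxyphenyl)-2-(4-hydroxy-3-methoxyphenyl)-3,7-dioxabicyclo[3.3.0]octan-1-ol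
Conditions: Bu4NF (1.2 equiv), AcOH (1.2 equiv), THF, 0 °C
Reagents that add atoms: none
Why: Fluoride cleavage of the aryl silyl ether; the acetic acid buffer keeps the liberated phenol protonated, so that ring 1 is not opened through a quinone methide and no stereocentre is disturbed.

## Compound list

1 | vanillin (4-hydroxy-3-methoxybenzaldehyde) | COc1cc(C=O)ccc1O | starting material
2 | dimethyl succinate | COC(=O)CCC(=O)OC | starting material
3 | (E)-4-(4-hydroxy-3-methoxyphenyl)-3-(methoxycarbonyl)but-3-enoic acid | COC(=O)/C(CC(=O)O)=C/c1ccc(O)c(OC)c1 | intermediate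
4 | (E)-3-(hydroxymethyl)-4-(4-hydroxy-3-methoxyphenyl)but-3-enoic acid | OC/C(CC(=O)O)=C/c1ccc(O)c(OC)c1 | intermediate (not isolated)
5 | (E)-4-(4-hydroxy-3-methoxybenzylidene)dihydrofuran-2(3H)-one | O=C1C/C(=C\c2ccc(O)c(OC)c2)CO1 | intermediate
6 | (E)-4-[3-methoxy-4-(triisopropylsilyloxy)benzylidene]dihydrofuran-2(3H)-one | O=C1C/C(=C\c2ccc(O[Si](C(C)C)(C(C)C)C(C)C)c(OC)c2)CO1 | intermediate
7 | (2S,3S)-2-[3-methoxy-4-(triisopropylsilyloxy)phenyl]-1,5-dioxaspiro[2.4]heptan-6-one | O=C1C[C@@]2(CO1)O[C@H]2c1ccc(O[Si](C(C)C)(C(C)C)C(C)C)c(OC)c1 | intermediate
8 | lithium 2-{(2S,3S)-2-(hydroxymethyl)-3-[3-methoxy-4-(triisopropylsilyloxy)phenyl]oxiran-2-yl}acetate | [Li+].[O-]C(=O)C[C@@]1(CO)O[C@H]1c1ccc(O[Si](C(C)C)(C(C)C)C(C)C)c(OC)c1 | intermediate (not isolated)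
9 | (4S,5R)-4-hydroxy-4-(hydroxymethyl)-5-[3-methoxy-4-(triisopropylsilyloxy)phenyl]dihydrofuran-2(3H)-one | COc1cc([C@H]2OC(=O)C[C@]2(O)CO)ccc1O[Si](C(C)C)(C(C)C)C(C)C | intermediate
10 | veratraldehyde (3,4-dimethoxybenzaldehyde) | COc1ccc(C=O)cc1OC | starting material
11 | 4-(dimethoxymethyl)-1,2-dimethoxybenzene | COc1ccc(C(OC)OC)cc1OC | intermediate (not isolated)
12 | (5S,6R)-2-(3,4-dimethoxyphenyl)-6-[3-methoxy-4-(triisopropylsilyloxy)phenyl]-1,3,7-trioxaspiro[4.4]nonan-8-one; both epimers at the acetal carbon form, the (2R) epimer is written | COc1cc([C@H]2OC(=O)C[C@]23CO[C@@H](c4ccc(OC)c(OC)c4)O3)ccc1O[Si](C(C)C)(C(C)C)C(C)C | intermediate (precursor of the key step)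
13 | (5S,6R)-2-(3,4-dimethoxyphenyl)-6-[3-methoxy-4-(triisopropylsilyloxy)phenyl]-8-(trimethylsilyloxy)-1,3,7-trioxaspiro[4.4]non-8-ene (silyl ketene acetal of 12) | COc1cc([C@H]2OC(O[Si](C)(C)C)=C[C@]23CO[C@@H](c4ccc(OC)c(OC)c4)O3)ccc1O[Si](C(C)C)(C(C)C)C(C)C | intermediate (not isolated)
14 | (E)-oxocarbenium trifluoromethanesulfonate from 13: O7=C6 cation carrying ring B, bound through C8 to C1, with Me3SiO on C1 and the silyl ketene acetal intact | COc1cc([C@H]2OC(O[Si](C)(C)C)=C[C@]2(O[Si](C)(C)C)C/[O+]=C/c2ccc(OC)c(OC)c2)ccc1O[Si](C(C)C)(C(C)C)C(C)C.[O-]S(=O)(=O)C(F)(F)F | intermediate (not isolated)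
15 | (1S,2R,5R,6S)-6-(3,4-dimethoxyphenyl)-2-[3-methoxy-4-(triisopropylsilyloxy)phenyl]-1-(trimethylsilyloxy)-3,7-dioxabicyclo[3.3.0]octan-4-one | COc1cc([C@H]2OC(=O)[C@@H]3[C@@H](c4ccc(OC)c(OC)c4)OC[C@]23O[Si](C)(C)C)ccc1O[Si](C(C)C)(C(C)C)C(C)C | intermediate (not isolated)
16 | (1S,2R,5R,6S)-6-(3,4-dimethoxyphenyl)-1-hydroxy-2-[3-methoxy-4-(triisopropylsilyloxy)phenyl]-3,7-dioxabicyclo[3.3.0]octan-4-one | COc1cc([C@H]2OC(=O)[C@@H]3[C@@H](c4ccc(OC)c(OC)c4)OC[C@]23O)ccc1O[Si](C(C)C)(C(C)C)C(C)C | intermediate (product of the key step)
17 | (3S,4R,5S)-5-(3,4-dimethoxyphenyl)-3-{(R)-hydroxy[3-methoxy-4-(triisopropylsilyloxy)phenyl]methyl}-4-(hydroxymethyl)oxolan-3-ol | COc1cc([C@@H](O)[C@@]2(O)CO[C@H](c3ccc(OC)c(OC)c3)[C@H]2CO)ccc1O[Si](C(C)C)(C(C)C)C(C)C | intermediate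
18 | {(2S,3R,4S)-2-(3,4-dimethoxyphenyl)-4-hydroxy-4-{(R)-hydroxy[3-methoxy-4-(triisopropylsilyloxy)phenyl]methyl}oxolan-3-yl}methyl methanesulfonate | COc1cc([C@@H](O)[C@@]2(O)CO[C@H](c3ccc(OC)c(OC)c3)[C@H]2COS(C)(=O)=O)ccc1O[Si](C(C)C)(C(C)C)C(C)C | intermediate (not isolated)
19 | (1S,2R,5R,6S)-6-(3,4-dimethoxyphenyl)-2-[3-methoxy-4-(triisopropylsilyloxy)phenyl]-3,7-dioxabicyclo[3.3.0]octan-1-ol | COc1cc([C@H]2OC[C@@H]3[C@@H](c4ccc(OC)c(OC)c4)OC[C@]23O)ccc1O[Si](C(C)C)(C(C)C)C(C)C | intermediate
20 | (1S,2R,5R,6S)-6-(3,4-dimethoxyphenyl)-2-(4-hydroxy-3-methoxyphenyl)-3,7-dioxabicyclo[3.3.0]octan-1-ol | COc1cc([C@H]2OC[C@@H]3[C@@H](c4ccc(OC)c(OC)c4)OC[C@]23O)ccc1O | target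

## Step count and least certain steps

Total: 10 steps. Longest linear sequence: 10 steps (1 to 20); 10 enters at step 6.

Step 7 (key step). The most likely failure is ionisation of the acetal on the primary side. That leaves a cationic oxygen on C1, β to the ketene acetal, and fragmentation to a butenolide with loss of the aldehyde could outrun the return to the acetal. Incomplete facial selectivity at C6 and Lewis-acid epimerisation at the benzylic lactone carbon C2 are the secondary risks. The fallback builds the same bond by a stepwise aldol. It sets out from 9, which is deprotonated at both hydroxyls and at C5 with LiN(i-Pr)2 (3.3 equiv, THF, −78 °C); as in a Fráter–Seebach reaction, the alkoxide on C1 cannot leave. Addition to 10 should occur anti to the C1 oxygen and to ring A, that is cis to C8, giving the aldol adduct F1 as both carbinol epimers. Catalytic camphorsulfonic acid in CH2Cl2 at 0 °C should ionise the veratryl carbinol, and capture by the C8 hydroxyl closes ring 2 with ring B on the convex face. The fallback comes back to the route at 16.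

Step 4. The β,γ-unsaturated lactone may isomerise into conjugation or hydrolyse in the carbonate buffer, and the facial selectivity for an exocyclic olefin with two similar allylic methylene groups may be insufficient. The fallback uses hydroxyl-directed epoxidation. It sets out from 6, which is opened with pyrrolidine and Me3Al (CH2Cl2, 0 °C → rt) to the hydroxy amide F2. Katsuki–Sharpless epoxidation with Ti(OiPr)4, L-(+)-diethyl tartrate and t-BuOOH (4 Å sieves, CH2Cl2, −20 °C) should give the (2S,3S)-epoxy alcohol F3. Dilute aqueous acetic acid then lets the amide oxygen open the epoxide at the benzylic carbon with inversion, and hydrolysis of the iminium ether gives the lactone. The fallback comes back at 9 and passes by 7 and 8.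

Step 5. With hydroxide present beside an epoxy alcohol, migration of the epoxide toward C8 (Payne type, which would invert C1) and loss of the aryl silyl ether can occur. On acidification the opening may run partly through an open benzylic cation, with loss of stereospecificity at C2. The fallback reverses the order of events. It sets out from 6, which is saponified first (LiOH, THF–H2O, 0 °C) to the lithium hydroxy enoate F4, so that no epoxide is present when hydroxide is. Shi epoxidation of this water-soluble salt under the conditions of step 4 should give 8 directly, and acidification as in step 5 gives 9. The fallback comes back to the route at 8.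

Step 1. Addition to the phenoxide-deactivated aldehyde may be slow, so that self-condensation of 2 takes over. The fallback masks the phenol for this step only. It sets out from 1, which is alkylated (allyl bromide, K2CO3, DMF) to the allyl ether F5. Stobbe condensation with 2 (NaOMe, MeOH, reflux) gives the allyl half-ester F6, and Pd(PPh3)4 with morpholine in THF removes the allyl group. The fallback comes back at 3.

Step 9. Sulfonylation may not discriminate well enough between the primary and the benzylic hydroxyl, and ionisation of the electron-rich benzylic carbinol would scramble C2. The fallback never opens ring 1. It sets out from 16, which is reduced with i-Bu2AlH (CH2Cl2, −78 °C) only as far as the lactol F7. Et3SiH and BF3·OEt2 (CH2Cl2, −78 °C) then remove the anomeric hydroxyl by hydride delivery to the O3=C4 oxocarbenium ion. The fallback comes back at 19 and passes by 17 and 18.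

## Further compounds

F1 | step 7 | (4S,5R)-3-[(3,4-dimethoxyphenyl)(hydroxy)methyl]-4-hydroxy-4-(hydroxymethyl)-5-[3-methoxy-4-(triisopropylsilyloxy)phenyl]dihydrofuran-2(3H)-one, C3 side chain cis to the hydroxymethyl group, both carbinol epimers | COc1cc([C@H]2OC(=O)[C@H](C(O)c3ccc(OC)c(OC)c3)[C@]2(O)CO)ccc1O[Si](C(C)C)(C(C)C)C(C)C
F2 | step 4 | (E)-3-(hydroxymethyl)-4-[3-methoxy-4-(triisopropylsilyloxy)phenyl]-1-(pyrrolidin-1-yl)but-3-en-1-one | OC/C(CC(=O)N1CCCC1)=C/c1ccc(O[Si](C(C)C)(C(C)C)C(C)C)c(OC)c1
F3 | step 4 | 2-{(2S,3S)-2-(hydroxymethyl)-3-[3-methoxy-4-(triisopropylsilyloxy)phenyl]oxiran-2-yl}-1-(pyrrolidin-1-yl)ethan-1-one | O=C(C[C@@]1(CO)O[C@H]1c1ccc(O[Si](C(C)C)(C(C)C)C(C)C)c(OC)c1)N1CCCC1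
F4 | step 5 | lithium (E)-3-(hydroxymethyl)-4-[3-methoxy-4-(triisopropylsilyloxy)phenyl]but-3-enoate | [Li+].[O-]C(=O)C/C(CO)=C\c1ccc(O[Si](C(C)C)(C(C)C)C(C)C)c(OC)c1
F5 | step 1 | 4-(allyloxy)-3-methoxybenzaldehyde | COc1cc(C=O)ccc1OCC=C
F6 | step 1 | (E)-4-[4-(allyloxy)-3-methoxyphenyl]-3-(methoxycarbonyl)but-3-enoic acid | COC(=O)/C(CC(=O)O)=C/c1ccc(OCC=C)c(OC)c1
F7 | step 9 | (1S,2R,5R,6S)-6-(3,4-dimethoxyphenyl)-2-[3-methoxy-4-(triisopropylsilyloxy)phenyl]-3,7-dioxabicyclo[3.3.0]octane-1,4-diol, both C4 epimers | COc1cc([C@H]2OC(O)[C@@H]3[C@@H](c4ccc(OC)c(OC)c4)OC[C@]23O)ccc1O[Si](C(C)C)(C(C)C)C(C)C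
A1 | alternative 1 | 1-(tert-butyldimethylsilyloxy)-2-[4-(tert-butyldimethylsilyloxy)-3-methoxyphenyl]-6-(3,4-dimethoxyphenyl)-3,7-dioxabicyclo[3.3.0]octan-8-one, configuration as in 20 | COc1cc([C@H]2OC[C@@H]3[C@@H](c4ccc(OC)c(OC)c4)OC(=O)[C@]23O[Si](C)(C)C(C)(C)C)ccc1O[Si](C)(C)C(C)(C)C
A2 | alternative 1 | (4R,5S)-3-(tert-butyldimethylsilyloxy)-5-(3,4-dimethoxyphenyl)-4-[(trimethylsilyloxy)methyl]dihydrofuran-2(3H)-one, either C3 epimer | C[Si](C)(C)OC[C@@H]1[C@@H](c2ccc(OC)c(OC)c2)OC(=O)C1O[Si](C)(C)C(C)(C)C
A3 | alternative 1 | 4-(tert-butyldimethylsilyloxy)-3-methoxybenzaldehyde | COc1cc(C=O)ccc1O[Si](C)(C)C(C)(C)C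
A4 | alternative 2 | 1-(tert-butyldimethylsilyloxy)-7-[4-(tert-butyldimethylsilyloxy)-3-methoxyphenyl]-4-(3,4-dimethoxyphenyl)-3-oxabicyclo[3.2.0]heptan-6-one, configuration as in 20 | COc1cc([C@H]2C(=O)[C@@H]3[C@@H](c4ccc(OC)c(OC)c4)OC[C@]23O[Si](C)(C)C(C)(C)C)ccc1O[Si](C)(C)C(C)(C)C
A5 | alternative 2 | (2S)-4-(tert-butyldimethylsilyloxy)-2-(3,4-dimethoxyphenyl)-2,5-dihydrofuran | CC(C)(C)[Si](C)(C)OC1=C[C@@H](c2ccc(OC)c(OC)c2)OC1
A6 | alternative 2 | [4-(tert-butyldimethylsilyloxy)-3-methoxyphenyl]acetyl chloride | COc1cc(CC(Cl)=O)ccc1O[Si](C)(C)C(C)(C)C
A7 | alternative 2 | [4-(tert-butyldimethylsilyloxy)-3-methoxyphenyl]ketene | COc1cc(C=C=O)ccc1O[Si](C)(C)C(C)(C)C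
A8 | alternative 2 | 1-(tert-butyldimethylsilyloxy)-2-[4-(tert-butyldimethylsilyloxy)-3-methoxyphenyl]-6-(3,4-dimethoxyphenyl)-3,7-dioxabicyclo[3.3.0]octan-4-one, configuration as in 16 | COc1cc([C@H]2OC(=O)[C@@H]3[C@@H](c4ccc(OC)c(OC)c4)OC[C@]23O[Si](C)(C)C(C)(C)C)ccc1O[Si](C)(C)C(C)(C)C
A9 | alternative 3 | (1S,2R,5R,6S)-2-[4-(tert-butyldimethylsilyloxy)-3-methoxyphenyl]-6-(3,4-dimethoxyphenyl)-3,7-dioxabicyclo[3.3.0]octan-1-ol | COc1cc([C@H]2OC[C@@H]3[C@@H](c4ccc(OC)c(OC)c4)OC[C@]23O)ccc1O[Si](C)(C)C(C)(C)C
A10 | alternative 3 | (4R,5S)-4-({[4-(tert-butyldimethylsilyloxy)-3-methoxyphenyl]methoxy}methyl)-5-(3,4-dimethoxyphenyl)dihydrofuran-3(2H)-one | COc1cc(COC[C@@H]2[C@@H](c3ccc(OC)c(OC)c3)OCC2=O)ccc1O[Si](C)(C)C(C)(C)C
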